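| setting | Monday's | Friday's | cedar | maple | ash | alder | oak |
|---|---|---|---|---|---|---|---|
| free monomer | 0.0086 M | 0.092 M | 0.010 M | 0.020 M | 0.040 M | 0.080 M | 0.15 M |
| initiator | 0.2 mol% | 0.2 mol% | 0.2 mol% | 0.2 mol% | 0.2 mol% | 0.2 mol% | 0.2 mol% |
| remark | run made earlier | run made earlier |  |  |  |  |  |
| time |  |  | 50 min | 50 min | 50 min | 50 min | 50 min |

| run | time / min | monomer in chains / % | free monomer / % |
|---|---|---|---|
| Monday's | 3.00 | 18.0 | 76.1 |
| Monday's | 8.00 | 22.1 | 51.4 |
| Monday's | 15.0 | 13.7 | 37.2 |
| Monday's | 25.0 | 6.7 | 26.4 |
| Monday's | 40.0 | 1.5 | 20.1 |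
| Friday's | 8.00 | 33.9 | 13.1 |
| Friday's | 15.0 | 12.0 | 3.9 |
| Friday's | 20.0 | 6.7 | 0.7 |
| Friday's | 30.0 | 2.4 | 0 |
| Friday's | 40.0 | 0.6 | 1.3 |

(standard deviation of a reading: 1 percentage point)

- what was read earlier has a scatter of 1 percentage point, one standard deviation
- "hardly changes" means that all values lie within two and a half points (for a concentration: within two and a half percent of the largest)

1. [monomer in chains] at the end for cedar, maple, ash, alder, oak, in this order
2. the course of these numbers from the first flask to the last (falls, then rises / rises, then falls / hardly changes / falls all the way / rises all the way)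

A one-step world demands that free monomer and monomer in chains add up to the charge. Friday's run refuses: at 30.0 min the two readings add up to 2.40%, so the rest stands in a pool that was not read, and it can fill from the chains.

How long, then, does monomer stay in chains? Between 8.00 min and 30.0 min of Friday's run the unread pool gains 45 percentage points. Dividing the area under the chain curve by that gain gives the chain life, the mean time monomer spends in chains before it leaves them, read as 5.67 min.

What does that mean at the end? The chain life is shorter than the 50 min of the flasks, so [monomer in chains] at the end is no harvest of the whole run. It is roughly the chain life times the late loss of free monomer.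

Which flask holds most? That loss in molar terms is a share of the charge, but the richer run keeps less free monomer late: 20.1% of its charge on Monday against 1.3% on Friday, both read at 40.0 min. This reckoning therefore expects a row that rises, then falls.

The forecast gives 9.000 × 10⁻⁵ M, 1.200 × 10⁻⁴ M, 1.180 × 10⁻⁴ M, 7.400 × 10⁻⁵ M, 2.900 × 10⁻⁵ M, so rises, then falls: “Dilute flasks have little charge; concentrated ones have exhausted their monomer.” Its drain is about 0.2 per minute, against 0.176 min⁻¹ read here.

The flasks give 9.56 × 10⁻⁵ M, 1.29 × 10⁻⁴ M, 1.31 × 10⁻⁴ M, 9.09 × 10⁻⁵ M, 4.92 × 10⁻⁵ M, so rises, then falls, and oak stands at 1.70 times its forecast value.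

    monomer in chains → over-reaction product (k = 0.00320 s⁻¹)
    2 growing radical → dead chain (k = 4.00 × 10⁸ M⁻¹ s⁻¹)
    initiator → 2 initiating radical (k = 0.00170 s⁻¹)
    free monomer + growing radical → monomer in chains + growing radical, rate k4*[growing radical]*[free monomer] (k = 1.90 × 10⁵ M⁻¹ s⁻¹)
    free monomer + initiating radical → growing radical + monomer in chains (k = 8.40 × 10⁶ M⁻¹ s⁻¹)

In cedar, initiator fell to 7.81% of its charge by 25.0 min and to 0.610% by 50.0 min, while free monomer went from 22.5% to 14.8% of its charge and monomer in chains kept turning into over-reaction product, 84.2% of the free monomer charged at the end. The chain life times the mean loss of free monomer over that second half gives 1.74% in chains for cedar, where the flask holds 0.956% at the end, and 0.0531% for oak, where the flask holds 0.0328%.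

The earlier runs and the new flask come from a simulation for an exercise; noise was put on by code.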